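The route hinges on taking ring B apart at C2, the lone sp3 carbon that carries ring C and sits between O1 and C3. Because C3 is attached to ring A and flanked by the ring D carbonyl, it maps onto the exocyclic carbon of an acyl ortho-quinone methide, while C2 maps onto the carbanion carbon of a benzylic sulfonium ylide. A single [4+1] annulation then makes C2–C3 and C2–O1, closes ring B and sets both stereocentres, C2 through the chiral thiolane and C3 by equilibration to trans. The partners are a racemic silyl-masked alpha-bromo deoxybenzoin bearing the C5 bromide and a twofold-symmetric thiolanium salt; Heck coupling at C5 and one hydrogenation finish.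

Key step: step 9

Remark (numbering): O1, C2, C3, C3a, C4–C7, C7a; ring A benzo, ring B dihydrofuran, ring C the aryl on C2, ring D the aroyl on C3, ring E the aryl ketone of the C5 chain; the target is (2S,3S), trans.

Remark (sense of induction): in benzylides of trans-2,5-dimethylthiolane the aryl group lies syn to the sulfur lone pair and the electrophile enters anti to the ring methyl that is cis to the ylide carbon; with invertive closure, and because C3 ranks below the aryl group at C2 (the reverse of the ranking at an epoxide carbon), this model predicts 2S from the (2S,5S) sulfide, so the (2S,5S) salt is used and is made from (2R,5R)-hexane-2,5-diol.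

Remark (supply): 1-[2,4-bis(benzyloxy)phenyl]ethan-1-one is taken as a catalogue compound; it is otherwise one benzylation from 2',4'-dihydroxyacetophenone.

Step 1
Reactants: 1 2-(5-bromo-2-hydroxyphenyl)acetic acid
Product: 3 2-[5-bromo-2-(tert-butyldimethylsilyloxy)phenyl]acetic acid, via bis-silylated acid 2 (not isolated)
Conditions: TBSCl (2.4 equiv), imidazole, DMF, rt; then AcOH/THF/H2O, rt
Reagents that add atoms: tert-butyldimethylsilyl chloride, CC(C)(C)[Si](C)(C)Cl
Why: Silylation of both the phenol and the acid followed by selective hydrolysis of the far more labile silyl ester leaves the aryl silyl ether, which later serves as the fluoride-labile trigger.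

Step 2
Reactants: 3 2-[5-bromo-2-(tert-butyldimethylsilyloxy)phenyl]acetic acid
Product: 5 2-[5-bromo-2-(tert-butyldimethylsilyloxy)phenyl]-N-methoxy-N-methylacetamide, via acyl imidazolide 4 (not isolated)
Conditions: CDI, CH2Cl2, rt; then MeNH(OMe)·HCl, rt
Reagents that add atoms: N,O-dimethylhydroxylamine hydrochloride, CNOC.Cl
Why: Activation of the acid as its acyl imidazolide and aminolysis (Weinreb amide synthesis) proceed under near-neutral conditions that the aryl silyl ether tolerates.

Step 3
Reactants: 6 4-bromoresorcinol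
Product: 7 2,4-bis(benzyloxy)-1-bromobenzene
Conditions: BnBr (2.2 equiv), K2CO3, DMF, 60 °C
Reagents that add atoms: benzyl bromide, BrCc1ccccc1
Why: Williamson etherification of both phenols installs benzyl groups, chosen so that every phenol protecting group of the route falls in the final hydrogenation.

Step 4
Reactants: 7 2,4-bis(benzyloxy)-1-bromobenzene; 5 2-[5-bromo-2-(tert-butyldimethylsilyloxy)phenyl]-N-methoxy-N-methylacetamide
Product: 9 1-[2,4-bis(benzyloxy)phenyl]-2-[5-bromo-2-(tert-butyldimethylsilyloxy)phenyl]ethan-1-one, via aryllithium 8 (not isolated)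
Conditions: 7, n-BuLi (1.0 equiv), THF, −78 °C; then 5, −78 °C; aq. NH4Cl
Reagents that add atoms: none
Why: Bromine–lithium exchange followed by Weinreb ketone synthesis stops at the chelated tetrahedral intermediate, and at −78 °C the ortho-alkoxy-stabilised aryllithium should neither exchange with the ring A bromide nor undergo Wittig rearrangement.

Step 5
Reactants: 9 1-[2,4-bis(benzyloxy)phenyl]-2-[5-bromo-2-(tert-butyldimethylsilyloxy)phenyl]ethan-1-one
Product: 11 rac-1-[2,4-bis(benzyloxy)phenyl]-2-bromo-2-[5-bromo-2-(tert-butyldimethylsilyloxy)phenyl]ethan-1-one, via lithium enolate 10 (not isolated)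
Conditions: LiN(SiMe3)2, THF, −78 °C; enolate added to NBS, THF, −78 °C; aq. NH4Cl
Reagents that add atoms: N-bromosuccinimide, O=C1CCC(=O)N1Br
Why: Bromination of the preformed enolate at the only enolisable position avoids electrophilic substitution on the electron-rich rings and any acid that would unmask the phenol, inverse addition suppresses proton transfer and dibromination, and the new stereocentre is racemic by design because step 9 erases it.

Step 6
Reactants: 12 (2R,5R)-hexane-2,5-diol
Product: 13 (2R,5R)-hexane-2,5-diyl dimethanesulfonate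
Conditions: MsCl, Et3N, CH2Cl2, 0 °C
Reagents that add atoms: methanesulfonyl chloride, CS(=O)(=O)Cl
Why: Mesylation activates both secondary alcohols with retention of configuration.

Step 7
Reactants: 13 (2R,5R)-hexane-2,5-diyl dimethanesulfonate
Product: 14 (2S,5S)-2,5-dimethylthiolane
Conditions: Na2S·9H2O, DMSO, rt
Reagents that add atoms: sodium sulfide, [Na+].[Na+].[S-2]
Why: Double SN2 displacement by sulfide, intermolecular and then 5-exo-tet, inverts both carbinol carbons and so converts the (2R,5R) dimesylate into the trans (2S,5S) thiolane.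

Step 8
Reactants: 14 (2S,5S)-2,5-dimethylthiolane; 15 4-(benzyloxy)benzyl chloride
Product: 16 (2S,5S)-1-[4-(benzyloxy)benzyl]-2,5-dimethylthiolan-1-ium tetrafluoroborate
Conditions: AgBF4, CH2Cl2, 0 °C to rt, dark
Reagents that add atoms: silver tetrafluoroborate, [Ag+].F[B-](F)(F)F
Why: S-Alkylation of the sulfide by the electron-rich benzylic chloride is driven by precipitation of AgCl, the twofold axis makes both sulfur lone pairs equivalent so that a single sulfonium salt forms, and the non-nucleophilic counter-ion prevents dealkylation.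

Step 9
Reactants: 11 rac-1-[2,4-bis(benzyloxy)phenyl]-2-bromo-2-[5-bromo-2-(tert-butyldimethylsilyloxy)phenyl]ethan-1-one; 16 (2S,5S)-1-[4-(benzyloxy)benzyl]-2,5-dimethylthiolan-1-ium tetrafluoroborate
Product: 20 [2,4-bis(benzyloxy)phenyl]{(2S,3S)-2-[4-(benzyloxy)phenyl]-5-bromo-2,3-dihydro-1-benzofuran-3-yl}methanone, via sulfonium ylide 17 (not isolated), via acyl ortho-quinone methide 18 (not isolated), via phenoxide sulfonium betaine 19 (not isolated)
Conditions: 16 (1.3 equiv), Cs2CO3, 4 Å MS, MeCN, 0 °C; then 11, CsF, 0 °C to rt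
Reagents that add atoms: none
Why: Proposed new method: fluoride strips the silyl group from 11, the phenoxide expels bromide by 1,4-elimination to give quinone methide 18 (both enantiomers of 11 converge on this planar species), carbonate turns 16 into ylide 17, the ylide carbon adds to the exocyclic carbon of 18 with rearomatisation of ring A to give betaine 19, and the phenoxide then displaces the thiolane at C2. The closest known reaction type is the [4+1] annulation of ortho-quinone methides generated in situ with sulfonium ylides to give trans-2,3-dihydrobenzofurans, combined with asymmetric benzylidene transfer from trans-2,5-dimethylthiolanium ylides to aldehydes; untested are the acyl group on the quinone methide and the chiral benzylide in this role. Ring B closes by 5-exo-tet SN2 attack of O1 on C2 with inversion. C2 is controlled by the twofold-symmetric thiolane: the aryl group of the ylide sits syn to the sulfur lone pair, the methyl group cis to the ylide carbon shields one face, the addition (irreversible because it restores aromaticity) gives the R sulfonium carbon of 19, and invertive closure turns it into 2S. C3 is under thermodynamic control, since its proton is alpha to the ketone and carbonate equilibrates any cis isomer to trans through the exocyclic enolate without cleaving C2–O1, that cleavage being the reverse of a disfavoured 5-endo-trig closure. The step needs carbon–carbon bond formation at the exocyclic carbon and ring closure faster than E1cB loss of the sulfide from 19 or attack of the ylide on a carbonyl group; the gain of aromaticity, the phenoxide held next to an excellent benzylic leaving group and the hindered, electron-rich ketones should secure this.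

Step 10
Reactants: 21 1-[2,4-bis(benzyloxy)phenyl]ethan-1-one
Product: 22 1-[2,4-bis(benzyloxy)phenyl]prop-2-en-1-one
Conditions: (CH2O)n, i-Pr2NH·CF3CO2H, CF3CO2H (cat.), THF, reflux
Reagents that add atoms: paraformaldehyde (as formaldehyde), C=O
Why: Mannich condensation with formaldehyde followed by elimination of the amine (direct alpha-methylenation of an aryl methyl ketone) gives the aryl vinyl ketone, which is stabilised with a trace of BHT and used promptly.

Step 11
Reactants: 20 [2,4-bis(benzyloxy)phenyl]{(2S,3S)-2-[4-(benzyloxy)phenyl]-5-bromo-2,3-dihydro-1-benzofuran-3-yl}methanone; 22 1-[2,4-bis(benzyloxy)phenyl]prop-2-en-1-one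
Product: 23 (E)-1-[2,4-bis(benzyloxy)phenyl]-3-{(2S,3S)-2-[4-(benzyloxy)phenyl]-3-[2,4-bis(benzyloxy)benzoyl]-2,3-dihydro-1-benzofuran-5-yl}prop-2-en-1-one
Conditions: Pd(P(t-Bu)3)2 (5 mol %), Cy2NMe, BHT (trace), 1,4-dioxane, rt to 50 °C
Reagents that add atoms: none
Why: Mizoroki–Heck coupling of the unhindered C5 aryl bromide with the terminal enone gives the E enone, and the bulky electron-rich phosphine allows near-ambient temperature with only a hindered tertiary amine as base, conditions under which C2 is untouched and C3 stays at its trans equilibrium position.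

Step 12
Reactants: 23 (E)-1-[2,4-bis(benzyloxy)phenyl]-3-{(2S,3S)-2-[4-(benzyloxy)phenyl]-3-[2,4-bis(benzyloxy)benzoyl]-2,3-dihydro-1-benzofuran-5-yl}prop-2-en-1-one
Product: 24 1-(2,4-dihydroxyphenyl)-3-[(2S,3S)-3-(2,4-dihydroxybenzoyl)-2-(4-hydroxyphenyl)-2,3-dihydro-1-benzofuran-5-yl]propan-1-one (CNP0136359.1)
Conditions: H2 (1 atm), Pd/C (10 %), EtOAc/MeOH, rt
Reagents that add atoms: none
Why: Heterogeneous hydrogenation saturates the enone double bond and hydrogenolyses all five benzyl aryl ethers in one operation, while the ortho-hydroxyaryl ketones and the cyclic benzylic C2–O1 bond reduce much more slowly and the neutral medium leaves both stereocentres alone.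

Compound list
1 | 2-(5-bromo-2-hydroxyphenyl)acetic acid | OC(=O)Cc1cc(Br)ccc1O | starting material
2 | tert-butyldimethylsilyl 2-[5-bromo-2-(tert-butyldimethylsilyloxy)phenyl]acetate | CC(C)(C)[Si](C)(C)OC(=O)Cc1cc(Br)ccc1O[Si](C)(C)C(C)(C)C | intermediate (not isolated)
3 | 2-[5-bromo-2-(tert-butyldimethylsilyloxy)phenyl]acetic acid | OC(=O)Cc1cc(Br)ccc1O[Si](C)(C)C(C)(C)C | intermediate
4 | 2-[5-bromo-2-(tert-butyldimethylsilyloxy)phenyl]-1-(imidazol-1-yl)ethan-1-one | O=C(Cc1cc(Br)ccc1O[Si](C)(C)C(C)(C)C)n1ccnc1 | intermediate (not isolated)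
5 | 2-[5-bromo-2-(tert-butyldimethylsilyloxy)phenyl]-N-methoxy-N-methylacetamide | CON(C)C(=O)Cc1cc(Br)ccc1O[Si](C)(C)C(C)(C)C | intermediate
6 | 4-bromoresorcinol | Oc1ccc(Br)c(O)c1 | starting material
7 | 2,4-bis(benzyloxy)-1-bromobenzene | Brc1ccc(OCc2ccccc2)cc1OCc1ccccc1 | intermediate
8 | [2,4-bis(benzyloxy)phenyl]lithium | [Li]c1ccc(OCc2ccccc2)cc1OCc1ccccc1 | intermediate (not isolated)
9 | 1-[2,4-bis(benzyloxy)phenyl]-2-[5-bromo-2-(tert-butyldimethylsilyloxy)phenyl]ethan-1-one | O=C(Cc1cc(Br)ccc1O[Si](C)(C)C(C)(C)C)c1ccc(OCc2ccccc2)cc1OCc1ccccc1 | intermediate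
10 | lithium (Z)-1-[2,4-bis(benzyloxy)phenyl]-2-[5-bromo-2-(tert-butyldimethylsilyloxy)phenyl]ethen-1-olate | [Li]O/C(=C\c1cc(Br)ccc1O[Si](C)(C)C(C)(C)C)c1ccc(OCc2ccccc2)cc1OCc1ccccc1 | intermediate (not isolated)
11 | rac-1-[2,4-bis(benzyloxy)phenyl]-2-bromo-2-[5-bromo-2-(tert-butyldimethylsilyloxy)phenyl]ethan-1-one (racemic) | O=C(C(Br)c1cc(Br)ccc1O[Si](C)(C)C(C)(C)C)c1ccc(OCc2ccccc2)cc1OCc1ccccc1 | intermediate
12 | (2R,5R)-hexane-2,5-diol | C[C@@H](O)CC[C@@H](C)O | starting material
13 | (2R,5R)-hexane-2,5-diyl dimethanesulfonate | C[C@@H](OS(C)(=O)=O)CC[C@@H](C)OS(C)(=O)=O | intermediate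
14 | (2S,5S)-2,5-dimethylthiolane | C[C@H]1CC[C@H](C)S1 | intermediate
15 | 4-(benzyloxy)benzyl chloride | ClCc1ccc(OCc2ccccc2)cc1 | starting material
16 | (2S,5S)-1-[4-(benzyloxy)benzyl]-2,5-dimethylthiolan-1-ium tetrafluoroborate | C[C@H]1CC[C@H](C)[S+]1Cc1ccc(OCc2ccccc2)cc1.F[B-](F)(F)F | intermediate
17 | (2S,5S)-2,5-dimethylthiolan-1-ium 4-(benzyloxy)benzylide | C[C@H]1CC[C@H](C)[S+]1[CH-]c1ccc(OCc2ccccc2)cc1 | intermediate (not isolated)
18 | 6-{2-[2,4-bis(benzyloxy)phenyl]-2-oxoethylidene}-4-bromocyclohexa-2,4-dien-1-one (geometry of the exocyclic double bond not assigned) | O=C1C=CC(Br)=CC1=CC(=O)c1ccc(OCc2ccccc2)cc1OCc1ccccc1 | intermediate (not isolated)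
19 | (2R,3R)-1-[2,4-bis(benzyloxy)phenyl]-3-[4-(benzyloxy)phenyl]-2-(5-bromo-2-oxidophenyl)-3-[(2S,5S)-2,5-dimethylthiolan-1-ium-1-yl]propan-1-one (zwitterion) | [O-]c1ccc(Br)cc1[C@H](C(=O)c1ccc(OCc2ccccc2)cc1OCc1ccccc1)[C@H](c1ccc(OCc2ccccc2)cc1)[S+]1[C@@H](C)CC[C@@H]1C | intermediate (not isolated)
20 | [2,4-bis(benzyloxy)phenyl]{(2S,3S)-2-[4-(benzyloxy)phenyl]-5-bromo-2,3-dihydro-1-benzofuran-3-yl}methanone | Brc1ccc2c(c1)[C@H](C(=O)c1ccc(OCc3ccccc3)cc1OCc1ccccc1)[C@@H](c1ccc(OCc3ccccc3)cc1)O2 | intermediate
21 | 1-[2,4-bis(benzyloxy)phenyl]ethan-1-one | CC(=O)c1ccc(OCc2ccccc2)cc1OCc1ccccc1 | starting material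
22 | 1-[2,4-bis(benzyloxy)phenyl]prop-2-en-1-one | C=CC(=O)c1ccc(OCc2ccccc2)cc1OCc1ccccc1 | intermediate
23 | (E)-1-[2,4-bis(benzyloxy)phenyl]-3-{(2S,3S)-2-[4-(benzyloxy)phenyl]-3-[2,4-bis(benzyloxy)benzoyl]-2,3-dihydro-1-benzofuran-5-yl}prop-2-en-1-one | O=C(/C=C/c1ccc2c(c1)[C@H](C(=O)c1ccc(OCc3ccccc3)cc1OCc1ccccc1)[C@@H](c1ccc(OCc3ccccc3)cc1)O2)c1ccc(OCc2ccccc2)cc1OCc1ccccc1 | intermediate
24 | 1-(2,4-dihydroxyphenyl)-3-[(2S,3S)-3-(2,4-dihydroxybenzoyl)-2-(4-hydroxyphenyl)-2,3-dihydro-1-benzofuran-5-yl]propan-1-one | O=C(CCc1ccc2c(c1)[C@H](C(=O)c1ccc(O)cc1O)[C@@H](c1ccc(O)cc1)O2)c1ccc(O)cc1O | target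

Total step count: 12
Longest linear sequence: 7 steps (steps 1, 2, 4, 5, 9, 11, 12)

Steps most likely to fail

Step 9 (the labelled step). The processes that may defeat it are:
- weak or reversed facial discrimination by the ylide, giving low enantiomeric purity (a reversed sense alone would be answered by the mirror-image sulfide, a change of reagent only);
- elimination of the sulfide from the betaine to an achiral alpha-aryl chalcone;
- interception of the quinone methide by water, fluoride or the enolate of the product;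
- abstraction of bromine from 11 by the soft ylide;
- closure of the freed phenoxide onto the neighbouring ketone.

The fallback uses known chemistry only, sets out from 1 and 15 and rejoins the route at 20. Fischer esterification of 1 (MeOH, H2SO4) should give methyl 2-(5-bromo-2-hydroxyphenyl)acetate F1. Williamson alkylation with 15 (K2CO3, DMF) should give methyl 2-{2-[4-(benzyloxy)benzyloxy]-5-bromophenyl}acetate F2. Regitz diazo transfer (4-acetamidobenzenesulfonyl azide, DBU, MeCN) should give methyl 2-{2-[4-(benzyloxy)benzyloxy]-5-bromophenyl}-2-diazoacetate F3. Enantioselective intramolecular carbenoid C–H insertion into the ether CH2 group, catalysed by dirhodium tetrakis[N-phthaloyl-(R)-tert-leucinate], Rh2(R-PTTL)4 (or its mirror image, whichever delivers 2S), in toluene at −60 °C should close ring B to the cis ester methyl (2S,3R)-2-[4-(benzyloxy)phenyl]-5-bromo-2,3-dihydro-1-benzofuran-3-carboxylate F4. NaOMe in MeOH should epimerise C3 to the trans ester methyl (2S,3S)-2-[4-(benzyloxy)phenyl]-5-bromo-2,3-dihydro-1-benzofuran-3-carboxylate F5. MeNH(OMe)·HCl with i-PrMgCl in THF at −20 °C should give the Weinreb amide (2S,3S)-2-[4-(benzyloxy)phenyl]-5-bromo-N-methoxy-N-methyl-2,3-dihydro-1-benzofuran-3-carboxamide F6, and aryllithium 8 (from 7 as in step 4) at −78 °C should convert it into 20.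

Step 11. The risks are polymerisation or phosphine-induced oligomerisation of vinyl ketone 22, sluggish oxidative addition of the electron-rich bromide, and hydrodebromination. The fallback replaces the Heck reaction by a homoenolate cross-coupling, sets out from 20 (partner from 7 through 8) and rejoins the route at 24. Aryllithium 8 added to excess methyl chloroformate should give methyl 2,4-bis(benzyloxy)benzoate F7. Kulinkovich cyclopropanation (EtMgBr, Ti(OiPr)4, THF) should give 1-[2,4-bis(benzyloxy)phenyl]cyclopropan-1-ol F8. Ring-opening coupling of F8 with 20 through a palladium homoenolate (Pd(OAc)2, XPhos, Cs2CO3, toluene, 80 °C) should give 1-[2,4-bis(benzyloxy)phenyl]-3-{(2S,3S)-2-[4-(benzyloxy)phenyl]-3-[2,4-bis(benzyloxy)benzoyl]-2,3-dihydro-1-benzofuran-5-yl}propan-1-one F9, and hydrogenolysis under the conditions of step 12 should give 24.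

Step 5. The risks are proton transfer between the product and unreacted enolate (dibromination together with returned ketone), migration of the silyl group to the enolate oxygen, and decomposition of the labile benzylic alpha-bromo ketone during isolation. The fallback brings bromine in as bromide instead of as an electrophile, sets out from 9 and rejoins the route at 11. Regitz diazo transfer to 9 (4-acetamidobenzenesulfonyl azide, DBU, MeCN) should give 1-[2,4-bis(benzyloxy)phenyl]-2-[5-bromo-2-(tert-butyldimethylsilyloxy)phenyl]-2-diazoethan-1-one F10. One equivalent of HBr in Et2O at −20 °C should then protonate the diazo carbon and displace nitrogen to give 11, which would be used without chromatography.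

Further compounds
F1 | step 9 | methyl 2-(5-bromo-2-hydroxyphenyl)acetate | COC(=O)Cc1cc(Br)ccc1O
F2 | step 9 | methyl 2-{2-[4-(benzyloxy)benzyloxy]-5-bromophenyl}acetate | COC(=O)Cc1cc(Br)ccc1OCc1ccc(OCc2ccccc2)cc1
F3 | step 9 | methyl 2-{2-[4-(benzyloxy)benzyloxy]-5-bromophenyl}-2-diazoacetate | COC(=O)C(=[N+]=[N-])c1cc(Br)ccc1OCc1ccc(OCc2ccccc2)cc1
F4 | step 9 | methyl (2S,3R)-2-[4-(benzyloxy)phenyl]-5-bromo-2,3-dihydro-1-benzofuran-3-carboxylate | Brc1ccc2c(c1)[C@@H](C(=O)OC)[C@@H](c1ccc(OCc3ccccc3)cc1)O2
F5 | step 9 | methyl (2S,3S)-2-[4-(benzyloxy)phenyl]-5-bromo-2,3-dihydro-1-benzofuran-3-carboxylate | Brc1ccc2c(c1)[C@H](C(=O)OC)[C@@H](c1ccc(OCc3ccccc3)cc1)O2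
F6 | step 9 | (2S,3S)-2-[4-(benzyloxy)phenyl]-5-bromo-N-methoxy-N-methyl-2,3-dihydro-1-benzofuran-3-carboxamide | Brc1ccc2c(c1)[C@H](C(=O)N(C)OC)[C@@H](c1ccc(OCc3ccccc3)cc1)O2
F7 | step 11 | methyl 2,4-bis(benzyloxy)benzoate | COC(=O)c1ccc(OCc2ccccc2)cc1OCc1ccccc1
F8 | step 11 | 1-[2,4-bis(benzyloxy)phenyl]cyclopropan-1-ol | OC1(CC1)c1ccc(OCc2ccccc2)cc1OCc1ccccc1
F9 | step 11 | 1-[2,4-bis(benzyloxy)phenyl]-3-{(2S,3S)-2-[4-(benzyloxy)phenyl]-3-[2,4-bis(benzyloxy)benzoyl]-2,3-dihydro-1-benzofuran-5-yl}propan-1-one | O=C(CCc1ccc2c(c1)[C@H](C(=O)c1ccc(OCc3ccccc3)cc1OCc1ccccc1)[C@@H](c1ccc(OCc3ccccc3)cc1)O2)c1ccc(OCc2ccccc2)cc1OCc1ccccc1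
F10 | step 5 | 1-[2,4-bis(benzyloxy)phenyl]-2-[5-bromo-2-(tert-butyldimethylsilyloxy)phenyl]-2-diazoethan-1-one | O=C(C(=[N+]=[N-])c1cc(Br)ccc1O[Si](C)(C)C(C)(C)C)c1ccc(OCc2ccccc2)cc1OCc1ccccc1
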